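## The problem

Compound 27 is an achiral, mirror-symmetric trimer of three fully substituted phloroglucinol rings. The central ring B carries an isovaleryl group and is joined through its two other carbons, by CH2 bridges, to C4 of two identical terminal rings A and C. Each terminal ring is numbered C1 (OMe), C2 (Me), C3 (OH), C4 (CH2 bridge), C5 (OH), C6 (isovaleryl). There is no stereocentre, so the whole difficulty is constitutional: six different substituents per terminal ring, and three ring oxygens of which only O1 is methylated. The diarylmethane bridges between electron-rich phenols are the fragile element. As free polyphenols they cleave and exchange under acid and base, and joining finished monomers with a one-carbon electrophile gives statistical mixtures. The free heptaphenol is also oxidation-prone, so the phenols should stay masked until a last, neutral step that spares the two aryl methyl ethers and three aryl ketones. The feature that opens the structure is the C1–C2 unit of each terminal ring (MeO–C=C–Me), which is the imprint of an ynol ether. The rest of the ring (C3 to C6, with oxygen at C3 and C5 and the bridge carbon on C4) is the imprint of a 4-(arylmethyl)-3-alkoxycyclobutenone.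

## Retrosynthesis

**27 from 26.** The seven O–H bonds are traced back to benzyl ethers. Benzyl is the one phenol mask that is removed under neutral conditions and is orthogonal to the two methyl ethers that must remain. Compound 26 is no simpler in carbon count, but it is stable to air, acid and base in a way 27 is not.

**26 from 25.** The two C6–C(=O) bonds of rings A and C are cut. An acyl group at C6 cannot pass through the ring-forming step, because C6 derives from C2 of the four-membered ring, which becomes the α-carbon of the vinylketene, and an acyl group there would change the ketene chemistry. Ring B, in contrast, carries its isovaleryl group from compound 2 onward. The ring that holds both bridges is therefore already deactivated, and only two acylations remain instead of three. The forward reaction must be a metal-free, weakly acidic acylation at the single open carbon of each terminal ring.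

**25 from 24.** The two C3–O–benzyl bonds are cut. Capping the free C3 phenols before acylation prevents O-acylation and keeps the phenolic rings from being protonated at the bridge carbon.

**24 from 16 and two molecules of 19 (key disconnection).** In each terminal ring the bonds C2–C3, C1–C6 and C3–C4 are cut. This removes both benzene rings and six C–C bonds at once. It leaves bis(cyclobutenone) 16, in which both bridges already sit at their final carbons of ring B, and 1-methoxypropyne 19, one molecule for each arm. The alternative of coupling finished rings through the bridges is rejected because it is statistical and reversible. The forward reaction must place the alkyne methyl carbon on the ketene carbonyl carbon. It then delivers O1 as methyl ether, O3 as free phenol and O5 as benzyl ether without any differentiation step.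

**16 from 7 and two molecules of 13.** Each cyclobutenone is cut across its C1–C2 and C3–C4 bonds into an aldoketene (15, from acid chloride 14 of diacid 7) and benzyloxyacetylene 13; the two arms of 7 consume one molecule of 13 each. The commercially available ethyl analogue of 13 followed by ether exchange is not used in the main route. Exchange through the free 1,3-dione would re-etherify at the more substituted enol, and the annulation would then swap the bridge-bearing carbon with the unsubstituted one. With 13 the benzyl ether is in place from the start and the regiochemistry is fixed by the cycloaddition.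

**13 from 8 and 9; 19 from 17.** Ynol ether 13 comes from benzyl alcohol 8 and trichloroethylene 9 by way of dichlorovinyl ether 11. Ynol ether 19 comes from chloroacetal 17 by elimination and C-methylation.

**7 from 4.** The Cα–Cβ bond of each propanoic acid chain is cut. The aldehyde carbons of 4 become the two bridge CH2 groups, and a reductive Knoevenagel homologation supplies the two carbons that become C4 and C3 of each terminal ring. No separate alkene reduction is needed, which would endanger the benzyl ethers.

**4 from 3, 2 and 1.** The benzyl ethers, the two formyl groups and the isovaleryl group are removed in turn, arriving at phloroglucinol 1. All three operations use the innate nucleophilicity of the phloroglucinol nucleus.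

## Roads not taken

Alternative 1: The terminal ring is cut at C1–C2 and C5–C6 into silyloxydiene A1 (1,1,3-tris(trimethylsilyloxy)penta-1,3-diene) and the push–pull ynone A2 (1-methoxy-5-methylhex-1-yn-3-one). A thermal [4+2] cycloaddition, loss of silanol and desilylation would give monomer A3 with all six substituents in place.
- Merits: the ketone arrives with the ring, so no Friedel–Crafts step is needed. The polarity match (methyl-bearing diene terminus to the methoxy-bearing alkyne carbon) gives the correct pattern. A3 is reached in very few steps.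
- Weak points: A1 is moisture-sensitive and its terminal methyl lowers reactivity. A2 is a deactivated dienophile. Above all, the route stops at a monomer. Two molecules of A3 must still be bridged to a ring B unit such as 2 with a one-carbon electrophile. Self-condensation of A3, over-reaction of 2 and equilibration of the bridged phenols all compete.
- Comparison: this road is shorter to a fully functionalised ring and avoids acylation in the presence of the bridges, which is a real advantage. The chosen plan sets against it that both bridges are fixed at defined carbons before either terminal ring exists, so no statistical coupling arises, and one thermal operation builds both rings.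

Alternative 2: All seven C–OH bonds are cut back to C–F. Heptafluoro trimer A4 would be treated with sodium benzyloxide A5 in a hot dipolar aprotic solvent to give hepta-O-benzyl compound A6 by sevenfold addition–elimination.
- Merits: every fluoride is ortho or para to a ketone. Fluoroarenes tolerate most C–C bond-forming chemistry. A6 is identical with 26, so the endgame would be the same single hydrogenolysis.
- Weak points: each alkoxy group introduced deactivates the ring for the next substitution, so the last displacements on ring B are expected to be slow. The methoxy groups ortho to the ketones are themselves leaving groups, which threatens the methyl/benzyl pattern. The enolisable ketones, the doubly benzylic CH2 groups and the polyfluoroaryl ketones (retro-Claisen cleavage) are all exposed to hot alkoxide. A4 also still needs the bridges, three acyl groups, two methyls and two methoxy groups on a polyfluorinated skeleton, so the C–C problem is moved, not solved.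
- Comparison: for oxygenation alone this is more step-economical than the chosen plan. The chosen plan brings each oxygen in with its carbon and already in its final protection state, under neutral conditions.

Alternative 3: The C1–O and C6–C(=O) bonds are cut. Fluoride would convert silylaryl triflate A7 into aryne A8, and isovaleric acid A9 would add across it with acyl transfer to give ortho-hydroxyaryl ketone A10.
- Merits: the ketone and the single free phenol O1 are created together on adjacent carbons. O1 is therefore marked for methylation without any selectivity problem, and the ketone is installed under neutral conditions.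
- Weak points: A7 needs a C-methylated phloroglucinol whose three oxygens are already differentiated (two benzyl, one triflate) and an ortho silyl group, which is several steps. The acid must add at the aryne carbon next to the methyl group, a selectivity that rests only on the remote benzyloxy group. Simple O-arylation without acyl transfer competes. After O-methylation and hydrogenolysis A10 gives the same monomer A3, so the bridging problem of alternative 1 returns.
- Comparison: this road is as elegant as the chosen key step in marking O1 and gentler in placing the ketone. It is longer than alternative 1 for the same monomer and shares its unselective trimer assembly, which the chosen plan avoids by building rings A and C on preformed bridges.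

Key step: step 9

Assumption: compounds 16, 21 and 23 are diastereomer mixtures; their stereocentres are all lost on aromatisation, so they are drawn without configuration.

## Route

Step 1
Reactants: 1 phloroglucinol
Product: 2 1-(2,4,6-trihydroxyphenyl)-3-methylbutan-1-one
Conditions: isovaleryl chloride (1.0 equiv), AlCl3 (3 equiv), PhNO2/CH2Cl2, 0 °C → 40 °C; aq HCl
Reagents that add atoms: isovaleryl chloride CC(C)CC(=O)Cl
Why: Friedel–Crafts C-acylation of phloroglucinol; the first acyl group deactivates the ring by conjugation and chelation, so one equivalent of acid chloride should stop at the monoketone.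

Step 2
Reactants: 2 1-(2,4,6-trihydroxyphenyl)-3-methylbutan-1-one
Product: 3 2,4,6-trihydroxy-5-(3-methylbutanoyl)benzene-1,3-dicarbaldehyde (jensenone)
Conditions: POCl3 (5 equiv), DMF (5 equiv), MeCN, 0 °C → rt; then H2O, 50 °C
Reagents that add atoms: N,N-dimethylformamide CN(C)C=O; water O
Why: Vilsmeier–Haack formylation; the two remaining ring carbons of the acylphloroglucinol are each flanked by two hydroxyls and should take up the chloroiminium electrophile twice, the aldehydes being released on aqueous work-up.

Step 3
Reactants: 3 2,4,6-trihydroxy-5-(3-methylbutanoyl)benzene-1,3-dicarbaldehyde (jensenone)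
Product: 4 2,4,6-tris(benzyloxy)-5-(3-methylbutanoyl)benzene-1,3-dicarbaldehyde
Conditions: BnBr (4 equiv), K2CO3 (4 equiv), n-Bu4NI (cat.), DMF, 60 °C
Reagents that add atoms: benzyl bromide BrCc1ccccc1
Why: Williamson O-benzylation; every ring carbon already bears a carbonyl substituent, so the phloroglucinolate can be alkylated cleanly only on oxygen, and hot DMF breaks the chelates.

Step 4
Reactants: 4 2,4,6-tris(benzyloxy)-5-(3-methylbutanoyl)benzene-1,3-dicarbaldehyde
Product: 7 3,3'-[2,4,6-tris(benzyloxy)-5-(3-methylbutanoyl)-1,3-phenylene]dipropanoic acid, via bis(arylidene Meldrum's acid) 5 (not isolated), via bis(arylmethyl Meldrum's acid) 6 (not isolated)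
Conditions: Meldrum's acid (2.4 equiv), HCO2H/Et3N (5:2), 95–100 °C; aq HCl
Reagents that add atoms: 2,2-dimethyl-1,3-dioxane-4,6-dione (Meldrum's acid) CC1(C)OC(=O)CC(=O)O1; water O
Why: Tandem Knoevenagel condensation, conjugate reduction by formate and hydrolytic decarboxylation, the known one-pot conversion of aryl aldehydes into 3-arylpropanoic acids; no palladium or hydride is present, so the benzyl ethers and the hindered aryl ketone should be untouched.

Step 5
Reactants: 8 benzyl alcohol; 9 trichloroethylene
Product: 11 benzyl (E)-1,2-dichlorovinyl ether, via dichloroacetylene 10 (not isolated)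
Conditions: KH (1.2 equiv), THF, 0 °C; then 9, −50 °C → rt
Reagents that add atoms: none
Why: Base-induced loss of HCl from 9 gives 10, to which the alkoxide adds in anti fashion; this is the general route to 1,2-dichlorovinyl ethers.

Step 6
Reactants: 11 benzyl (E)-1,2-dichlorovinyl ether
Product: 13 benzyloxyacetylene (benzyl ethynyl ether), via lithium benzyloxyacetylide 12 (not isolated)
Conditions: n-BuLi (2.2 equiv), Et2O, −78 → −40 °C; MeOH (1.1 equiv), −78 °C; cold aqueous work-up, kept as a CH2Cl2 solution at ≤ 0 °C
Reagents that add atoms: none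
Why: Deprotonation, β-elimination of LiCl and chlorine–lithium exchange give acetylide 12, which is protonated cold; 13 is used at once in solution because benzyl alkynyl ethers rearrange sigmatropically on warming.

Step 7
Reactants: 7 3,3'-[2,4,6-tris(benzyloxy)-5-(3-methylbutanoyl)-1,3-phenylene]dipropanoic acid; 13 benzyloxyacetylene (two molecules incorporated)
Product: 16 1-[2,4,6-tris(benzyloxy)-3,5-bis{[2-(benzyloxy)-4-oxocyclobut-2-en-1-yl]methyl}phenyl]-3-methylbutan-1-one (diastereomer mixture), via bis(acid chloride) 14 (not isolated), via bis(ketene) 15 (not isolated)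
Conditions: (COCl)2, DMF (cat.), CH2Cl2, 0 °C → rt, evaporate; then 13 (6 equiv), Et3N (2.4 equiv, syringe pump), CH2Cl2, 0 °C → rt
Reagents that add atoms: none
Why: Dehydrochlorination of each 3-arylpropanoyl chloride gives an aldoketene, and each of the two ketene arms takes up one molecule of 13 in a [2+2] cycloaddition; the unsubstituted alkyne carbon bonds to the ketene carbonyl carbon, so the benzyloxy group ends at C3 and the arylmethyl group at C4 of each cyclobutenone. Slow base addition into excess alkyne should suppress ketene dimerisation; the two new stereocentres form without control and are erased in step 9.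

Step 8
Reactants: 17 chloroacetaldehyde dimethyl acetal
Product: 19 1-methoxypropyne, via sodium methoxyacetylide 18 (not isolated)
Conditions: NaNH2 (3 equiv), liq. NH3, −33 °C; then MeI, −50 °C; distilled into a cold receiver
Reagents that add atoms: iodomethane CI
Why: Two eliminations and a deprotonation by NaNH2 convert the chloroacetal into acetylide 18, which is C-methylated in liquid ammonia; this is the standard preparation of 1-alkoxyalk-1-ynes.

Step 9
Reactants: 16 1-[2,4,6-tris(benzyloxy)-3,5-bis{[2-(benzyloxy)-4-oxocyclobut-2-en-1-yl]methyl}phenyl]-3-methylbutan-1-one; 19 1-methoxypropyne (two molecules incorporated)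
Product: 24 1-[2,4,6-tris(benzyloxy)-3,5-bis{[6-(benzyloxy)-2-hydroxy-4-methoxy-3-methylphenyl]methyl}phenyl]-3-methylbutan-1-one, via bis(vinylketene) 20 (not isolated), via bis(alkenylcyclobutenone) 21 (not isolated), via bis(dienylketene) 22 (not isolated), via bis(cyclohexadienone) 23 (not isolated)
Conditions: 19 (6–8 equiv), PhMe, sealed tube, 80 °C → 110 °C
Reagents that add atoms: none
Why: This is a thermal Danheiser benzannulation run in both arms at once, each arm taking up one molecule of 19. Each 3-benzyloxycyclobutenone opens by conrotatory 4π electrocyclic cleavage of its C1–C4 bond to alkoxyvinylketene 20, the arylmethyl group rotating outward so that it cannot pass hydrogen to the ketene by a 1,5-shift. The ketene C=C then adds 19 in a regiospecific [2+2] cycloaddition: the nucleophilic methyl-bearing alkyne carbon bonds to the ketene carbonyl carbon (new C2–C3) and the methoxy-bearing carbon to the ketene α-carbon (new C1–C6), giving 21. A second, reversible 4π opening gives dienylketene 22, and the isomer with the alkenyl group turned inward closes each benzene ring by a thermal disrotatory 6π electrocyclisation that joins the ketene carbon to the arylmethyl-bearing terminus (new C3–C4), after which cyclohexadienone 23 tautomerises to the phenol. The closest known reaction type is the benzannulation of cyclobutenones with alkoxyalkynes to resorcinol monoethers; the 3-alkoxy donor on the four-membered ring is an extension within that class, supported by the known thermal opening of alkoxycyclobutenones to vinylketenes. The stereocentres of 16, 21 and 23 are all destroyed on the way, so no stereocontrol is needed. The one selectivity required is the orientation of the [2+2] step, which the strong polarisation of the ynol ether secures, placing Me at C2 between OMe at C1 and the new free OH at C3. Each terminal ring therefore emerges with its three oxygens already distinguished: O1 methyl, O3 free, O5 benzyl.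

Step 10
Reactants: 24 1-[2,4,6-tris(benzyloxy)-3,5-bis{[6-(benzyloxy)-2-hydroxy-4-methoxy-3-methylphenyl]methyl}phenyl]-3-methylbutan-1-one
Product: 25 1-[2,4,6-tris(benzyloxy)-3,5-bis{[2,6-bis(benzyloxy)-4-methoxy-3-methylphenyl]methyl}phenyl]-3-methylbutan-1-one
Conditions: BnBr (3 equiv), K2CO3 (4 equiv), n-Bu4NI (cat.), DMF, 60 °C
Reagents that add atoms: benzyl bromide BrCc1ccccc1
Why: Williamson etherification of the two hindered C3 phenols; capping them prevents O-acylation and ipso-protonation of the phenolic rings in the next step, and the ketone and aryl methyl ethers are inert to K2CO3.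

Step 11
Reactants: 25 1-[2,4,6-tris(benzyloxy)-3,5-bis{[2,6-bis(benzyloxy)-4-methoxy-3-methylphenyl]methyl}phenyl]-3-methylbutan-1-one
Product: 26 1-[2,4,6-tris(benzyloxy)-3,5-bis{[2,6-bis(benzyloxy)-4-methoxy-3-methyl-5-(3-methylbutanoyl)phenyl]methyl}phenyl]-3-methylbutan-1-one
Conditions: isovaleric acid (6 equiv), (CF3CO)2O (6 equiv), 85% H3PO4 (cat.), CH2Cl2, 0 °C → rt
Reagents that add atoms: isovaleric acid CC(C)CC(=O)O
Why: Friedel–Crafts acylation by the mixed trifluoroacetic anhydride, a metal-free variant known for trialkoxybenzenes. C6 is the only unsubstituted carbon of each terminal ring and is flanked by OMe and OBn, while ring B is fully substituted and deactivated by its ketone, so only the two desired carbons can react.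

Step 12
Reactants: 26 1-[2,4,6-tris(benzyloxy)-3,5-bis{[2,6-bis(benzyloxy)-4-methoxy-3-methyl-5-(3-methylbutanoyl)phenyl]methyl}phenyl]-3-methylbutan-1-one
Product: 27 1-[2,4,6-trihydroxy-3,5-bis{[2,6-dihydroxy-4-methoxy-3-methyl-5-(3-methylbutanoyl)phenyl]methyl}phenyl]-3-methylbutan-1-one (CNP0158539.0)
Conditions: H2 (1 atm), 10% Pd/C, EtOAc/MeOH, rt
Reagents that add atoms: none
Why: Hydrogenolysis of seven aryl benzyl ethers; aryl methyl ethers, the hindered chelated aryl ketones and the diarylmethane C–C bonds should be stable under neutral hydrogenation, so the sensitive polyphenol is unmasked only in this last step.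

## Compound list

1 | phloroglucinol | Oc1cc(O)cc(O)c1 | starting material
2 | 1-(2,4,6-trihydroxyphenyl)-3-methylbutan-1-one | CC(C)CC(=O)c1c(O)cc(O)cc1O | intermediate
3 | 2,4,6-trihydroxy-5-(3-methylbutanoyl)benzene-1,3-dicarbaldehyde (jensenone) | CC(C)CC(=O)c1c(O)c(C=O)c(O)c(C=O)c1O | intermediate
4 | 2,4,6-tris(benzyloxy)-5-(3-methylbutanoyl)benzene-1,3-dicarbaldehyde | CC(C)CC(=O)c1c(OCc2ccccc2)c(C=O)c(OCc2ccccc2)c(C=O)c1OCc1ccccc1 | intermediate
5 | bis(arylidene Meldrum's acid): both CHO groups of 4 condensed with Meldrum's acid | CC(C)CC(=O)c1c(OCc2ccccc2)c(C=C2C(=O)OC(C)(C)OC2=O)c(OCc2ccccc2)c(C=C2C(=O)OC(C)(C)OC2=O)c1OCc1ccccc1 | intermediate (not isolated)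
6 | bis(arylmethyl Meldrum's acid): conjugate-reduced form of 5 | CC(C)CC(=O)c1c(OCc2ccccc2)c(CC2C(=O)OC(C)(C)OC2=O)c(OCc2ccccc2)c(CC2C(=O)OC(C)(C)OC2=O)c1OCc1ccccc1 | intermediate (not isolated)
7 | 3,3'-[2,4,6-tris(benzyloxy)-5-(3-methylbutanoyl)-1,3-phenylene]dipropanoic acid | CC(C)CC(=O)c1c(OCc2ccccc2)c(CCC(=O)O)c(OCc2ccccc2)c(CCC(=O)O)c1OCc1ccccc1 | intermediate
8 | benzyl alcohol | OCc1ccccc1 | starting material
9 | trichloroethylene | ClC=C(Cl)Cl | starting material
10 | dichloroacetylene | ClC#CCl | intermediate (not isolated)
11 | benzyl (E)-1,2-dichlorovinyl ether | Cl/C=C(/Cl)OCc1ccccc1 | intermediate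
12 | lithium benzyloxyacetylide | [Li]C#COCc1ccccc1 | intermediate (not isolated)
13 | benzyloxyacetylene (benzyl ethynyl ether) | C#COCc1ccccc1 | intermediate
14 | bis(acid chloride) of 7 | CC(C)CC(=O)c1c(OCc2ccccc2)c(CCC(=O)Cl)c(OCc2ccccc2)c(CCC(=O)Cl)c1OCc1ccccc1 | intermediate (not isolated)
15 | bis(ketene): both arms ArCH2CH=C=O | CC(C)CC(=O)c1c(OCc2ccccc2)c(CC=C=O)c(OCc2ccccc2)c(CC=C=O)c1OCc1ccccc1 | intermediate (not isolated)
16 | 1-[2,4,6-tris(benzyloxy)-3,5-bis{[2-(benzyloxy)-4-oxocyclobut-2-en-1-yl]methyl}phenyl]-3-methylbutan-1-one (meso and racemic diastereomers) | CC(C)CC(=O)c1c(OCc2ccccc2)c(CC2C(=O)C=C2OCc2ccccc2)c(OCc2ccccc2)c(CC2C(=O)C=C2OCc2ccccc2)c1OCc1ccccc1 | intermediate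
17 | chloroacetaldehyde dimethyl acetal | COC(CCl)OC | starting material
18 | sodium methoxyacetylide | [Na]C#COC | intermediate (not isolated)
19 | 1-methoxypropyne | CC#COC | intermediate
20 | bis(vinylketene): both arms ArCH2–CH=C(OBn)–CH=C=O, arylmethyl trans to the ketene carbon | CC(C)CC(=O)c1c(OCc2ccccc2)c(C/C=C(/C=C=O)OCc2ccccc2)c(OCc2ccccc2)c(C/C=C(/C=C=O)OCc2ccccc2)c1OCc1ccccc1 | intermediate (not isolated)
21 | bis(alkenylcyclobutenone): both arms 4-[1-(benzyloxy)-3-arylprop-1-enyl]-3-methoxy-2-methylcyclobut-2-en-1-one | CC(C)CC(=O)c1c(OCc2ccccc2)c(C/C=C(/C2C(=O)C(C)=C2OC)OCc2ccccc2)c(OCc2ccccc2)c(C/C=C(/C2C(=O)C(C)=C2OC)OCc2ccccc2)c1OCc1ccccc1 | intermediate (not isolated)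
22 | bis(dienylketene): both arms ArCH2–CH=C(OBn)–CH=C(OMe)–C(Me)=C=O, drawn as the isomer that can cyclise | CC(C)CC(=O)c1c(OCc2ccccc2)c(C/C=C(/C=C(\C(C)=C=O)OC)OCc2ccccc2)c(OCc2ccccc2)c(C/C=C(/C=C(\C(C)=C=O)OC)OCc2ccccc2)c1OCc1ccccc1 | intermediate (not isolated)
23 | bis(cyclohexadienone): both arms 6-(arylmethyl)-5-(benzyloxy)-3-methoxy-2-methylcyclohexa-2,4-dien-1-one | CC(C)CC(=O)c1c(OCc2ccccc2)c(CC2C(=O)C(C)=C(OC)C=C2OCc2ccccc2)c(OCc2ccccc2)c(CC2C(=O)C(C)=C(OC)C=C2OCc2ccccc2)c1OCc1ccccc1 | intermediate (not isolated)
24 | 1-[2,4,6-tris(benzyloxy)-3,5-bis{[6-(benzyloxy)-2-hydroxy-4-methoxy-3-methylphenyl]methyl}phenyl]-3-methylbutan-1-one | CC(C)CC(=O)c1c(OCc2ccccc2)c(Cc2c(O)c(C)c(OC)cc2OCc2ccccc2)c(OCc2ccccc2)c(Cc2c(O)c(C)c(OC)cc2OCc2ccccc2)c1OCc1ccccc1 | intermediate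
25 | 1-[2,4,6-tris(benzyloxy)-3,5-bis{[2,6-bis(benzyloxy)-4-methoxy-3-methylphenyl]methyl}phenyl]-3-methylbutan-1-one | CC(C)CC(=O)c1c(OCc2ccccc2)c(Cc2c(OCc3ccccc3)c(C)c(OC)cc2OCc2ccccc2)c(OCc2ccccc2)c(Cc2c(OCc3ccccc3)c(C)c(OC)cc2OCc2ccccc2)c1OCc1ccccc1 | intermediate
26 | 1-[2,4,6-tris(benzyloxy)-3,5-bis{[2,6-bis(benzyloxy)-4-methoxy-3-methyl-5-(3-methylbutanoyl)phenyl]methyl}phenyl]-3-methylbutan-1-one | CC(C)CC(=O)c1c(OCc2ccccc2)c(Cc2c(OCc3ccccc3)c(C)c(OC)c(C(=O)CC(C)C)c2OCc2ccccc2)c(OCc2ccccc2)c(Cc2c(OCc3ccccc3)c(C)c(OC)c(C(=O)CC(C)C)c2OCc2ccccc2)c1OCc1ccccc1 | intermediate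
27 | 1-[2,4,6-trihydroxy-3,5-bis{[2,6-dihydroxy-4-methoxy-3-methyl-5-(3-methylbutanoyl)phenyl]methyl}phenyl]-3-methylbutan-1-one (CNP0158539.0) | COc1c(C)c(O)c(Cc2c(O)c(Cc3c(O)c(C)c(OC)c(C(=O)CC(C)C)c3O)c(O)c(C(=O)CC(C)C)c2O)c(O)c1C(=O)CC(C)C | target

## Step count and risks

Total step count: 12. Longest linear sequence: 9 steps (steps 1, 2, 3, 4, 7, 9, 10, 11, 12 from phloroglucinol). Steps 5 and 6 (reagent 13) and step 8 (reagent 19) are side branches.

**Step 9 (key step).** The most likely failure is loss of the alkoxyvinylketene before the ynol ether captures it. It can dimerise, or it can acylate a phenol already formed in the other arm, giving esters and oligomers. Capture may be slow because 19 is volatile and only moderately nucleophilic, and a 3-alkoxy donor on the cyclobutenone is at the edge of the known scope. Incomplete reaction of one arm is the second concern. The fallback sets out from 16 and changes the ketenophile and the way O1 is marked. Heating 16 with the non-volatile, more nucleophilic 1-(triisopropylsiloxy)propyne F1 (from ethyl acetate by Kowalski ester homologation and silylation with i-Pr3SiCl) should give the bis(silyl ether) bis-phenol F2 with the same regiochemistry. Benzylation of the C3 phenols (BnBr, NaH, THF, 0 °C) then gives the bis(silyl ether) hepta-benzyl ether F3, and n-Bu4NF in THF frees O1 to give the bis-phenol F4. MeI and K2CO3 in acetone methylate O1, and the sequence comes back to the route at 25.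

**Step 7.** The most likely failure is dimerisation of the aldoketene, within or between molecules, outrunning the cycloaddition. Thermal rearrangement of the labile benzyl ynol ether 13 would further reduce the yield of material with both arms cyclised. The fallback sets out from 7. The same acid chloride and ketene generation is run with commercial ethoxyacetylene (robust and usable in large excess) to give the bis(3-ethoxycyclobutenone) F5. The ethoxy groups are then exchanged by acid-catalysed addition–elimination with benzyl alcohol (pyridinium p-toluenesulfonate, benzene, 4 Å sieves, 40 °C, ethanol removed), the alkoxy exchange familiar from squarate esters. Conditions must be strictly anhydrous so that the free 1,3-dione, and with it the wrong enol ether, is never formed. This comes back to the route at 16.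

**Step 11.** The most likely failure is acid-induced scission or migration of the diarylmethane bridges by ipso-protonation of the electron-rich terminal rings. Benzyl transfer under trifluoroacetic acid and incomplete second acylation at the crowded C6 are further risks. The fallback sets out from 25 and avoids acylium chemistry. Vilsmeier–Haack formylation (POCl3, DMF) at the two C6 positions gives the bis-aldehyde F6. Addition of i-BuMgBr at −78 °C, where the hindered ring B ketone should not compete, gives the bis-carbinol F7 as a diastereomer mixture whose stereocentres are then erased. Dess–Martin oxidation comes back to the route at 26.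

**Step 3.** The most likely failure is incomplete etherification of the strongly chelated, weakly nucleophilic triacylphloroglucinolate, or C-benzylation at an acyl-bearing carbon with loss of aromaticity. The fallback sets out from 2 and avoids alkylating a triacyl phenol. Benzylation at the monoketone stage (BnBr, K2CO3, DMF) gives 1-[2,4,6-tris(benzyloxy)phenyl]-3-methylbutan-1-one F8, and NBS in MeCN then gives the 3,5-dibromide F9. Double Negishi coupling with BrZnCH2CH2CO2Et (Pd(OAc)2, SPhos, THF) gives the diethyl dipropanoate F10, and LiOH in aqueous THF comes back to the route at 7, bypassing 3 and 4.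

## Further compounds

F1 | step 9 | 1-(triisopropylsiloxy)propyne | CC#CO[Si](C(C)C)(C(C)C)C(C)C
F2 | step 9 | 1-[2,4,6-tris(benzyloxy)-3,5-bis{[6-(benzyloxy)-2-hydroxy-3-methyl-4-(triisopropylsiloxy)phenyl]methyl}phenyl]-3-methylbutan-1-one | CC(C)CC(=O)c1c(OCc2ccccc2)c(Cc2c(O)c(C)c(O[Si](C(C)C)(C(C)C)C(C)C)cc2OCc2ccccc2)c(OCc2ccccc2)c(Cc2c(O)c(C)c(O[Si](C(C)C)(C(C)C)C(C)C)cc2OCc2ccccc2)c1OCc1ccccc1
F3 | step 9 | 1-[2,4,6-tris(benzyloxy)-3,5-bis{[2,6-bis(benzyloxy)-3-methyl-4-(triisopropylsiloxy)phenyl]methyl}phenyl]-3-methylbutan-1-one | CC(C)CC(=O)c1c(OCc2ccccc2)c(Cc2c(OCc3ccccc3)c(C)c(O[Si](C(C)C)(C(C)C)C(C)C)cc2OCc2ccccc2)c(OCc2ccccc2)c(Cc2c(OCc3ccccc3)c(C)c(O[Si](C(C)C)(C(C)C)C(C)C)cc2OCc2ccccc2)c1OCc1ccccc1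
F4 | step 9 | 1-[2,4,6-tris(benzyloxy)-3,5-bis{[2,6-bis(benzyloxy)-4-hydroxy-3-methylphenyl]methyl}phenyl]-3-methylbutan-1-one | CC(C)CC(=O)c1c(OCc2ccccc2)c(Cc2c(OCc3ccccc3)c(C)c(O)cc2OCc2ccccc2)c(OCc2ccccc2)c(Cc2c(OCc3ccccc3)c(C)c(O)cc2OCc2ccccc2)c1OCc1ccccc1
F5 | step 7 | 1-[2,4,6-tris(benzyloxy)-3,5-bis{[2-ethoxy-4-oxocyclobut-2-en-1-yl]methyl}phenyl]-3-methylbutan-1-one (diastereomer mixture) | CC(C)CC(=O)c1c(OCc2ccccc2)c(CC2C(=O)C=C2OCC)c(OCc2ccccc2)c(CC2C(=O)C=C2OCC)c1OCc1ccccc1
F6 | step 11 | 1-[2,4,6-tris(benzyloxy)-3,5-bis{[2,6-bis(benzyloxy)-5-formyl-4-methoxy-3-methylphenyl]methyl}phenyl]-3-methylbutan-1-one | CC(C)CC(=O)c1c(OCc2ccccc2)c(Cc2c(OCc3ccccc3)c(C)c(OC)c(C=O)c2OCc2ccccc2)c(OCc2ccccc2)c(Cc2c(OCc3ccccc3)c(C)c(OC)c(C=O)c2OCc2ccccc2)c1OCc1ccccc1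
F7 | step 11 | 1-[2,4,6-tris(benzyloxy)-3,5-bis{[2,6-bis(benzyloxy)-5-(1-hydroxy-3-methylbutyl)-4-methoxy-3-methylphenyl]methyl}phenyl]-3-methylbutan-1-one (diastereomer mixture) | CC(C)CC(=O)c1c(OCc2ccccc2)c(Cc2c(OCc3ccccc3)c(C)c(OC)c(C(O)CC(C)C)c2OCc2ccccc2)c(OCc2ccccc2)c(Cc2c(OCc3ccccc3)c(C)c(OC)c(C(O)CC(C)C)c2OCc2ccccc2)c1OCc1ccccc1
F8 | step 3 | 1-[2,4,6-tris(benzyloxy)phenyl]-3-methylbutan-1-one | CC(C)CC(=O)c1c(OCc2ccccc2)cc(OCc2ccccc2)cc1OCc1ccccc1
F9 | step 3 | 1-[2,4,6-tris(benzyloxy)-3,5-dibromophenyl]-3-methylbutan-1-one | CC(C)CC(=O)c1c(OCc2ccccc2)c(Br)c(OCc2ccccc2)c(Br)c1OCc1ccccc1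
F10 | step 3 | diethyl 3,3'-[2,4,6-tris(benzyloxy)-5-(3-methylbutanoyl)-1,3-phenylene]dipropanoate | CC(C)CC(=O)c1c(OCc2ccccc2)c(CCC(=O)OCC)c(OCc2ccccc2)c(CCC(=O)OCC)c1OCc1ccccc1
A1 | alternative 1 | 1,1,3-tris(trimethylsilyloxy)penta-1,3-diene | CC=C(O[Si](C)(C)C)C=C(O[Si](C)(C)C)O[Si](C)(C)C
A2 | alternative 1 | 1-methoxy-5-methylhex-1-yn-3-one | COC#CC(=O)CC(C)C
A3 | alternative 1 | 1-(4,6-dihydroxy-2-methoxy-3-methylphenyl)-3-methylbutan-1-one | COc1c(C)c(O)cc(O)c1C(=O)CC(C)C
A4 | alternative 2 | heptafluoro trimer (all seven hydroxyls of 27 replaced by fluorine) | COc1c(C)c(F)c(Cc2c(F)c(Cc3c(F)c(C)c(OC)c(C(=O)CC(C)C)c3F)c(F)c(C(=O)CC(C)C)c2F)c(F)c1C(=O)CC(C)C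
A5 | alternative 2 | sodium benzyloxide | [Na+].[O-]Cc1ccccc1
A6 | alternative 2 | hepta-O-benzyl target (identical with 26) | COc1c(C)c(OCc2ccccc2)c(Cc2c(OCc3ccccc3)c(Cc3c(OCc4ccccc4)c(C)c(OC)c(C(=O)CC(C)C)c3OCc3ccccc3)c(OCc3ccccc3)c(C(=O)CC(C)C)c2OCc2ccccc2)c(OCc2ccccc2)c1C(=O)CC(C)C
A7 | alternative 3 | 3,5-bis(benzyloxy)-2-methyl-6-(trimethylsilyl)phenyl trifluoromethanesulfonate | Cc1c(OS(=O)(=O)C(F)(F)F)c([Si](C)(C)C)c(OCc2ccccc2)cc1OCc1ccccc1
A8 | alternative 3 | 3,5-bis(benzyloxy)-6-methylbenzyne | CC1=C(OCc2ccccc2)C=C(OCc2ccccc2)C#C1
A9 | alternative 3 | isovaleric acid | CC(C)CC(=O)O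
A10 | alternative 3 | 1-[2,4-bis(benzyloxy)-6-hydroxy-5-methylphenyl]-3-methylbutan-1-one | CC(C)CC(=O)c1c(O)c(C)c(OCc2ccccc2)cc1OCc1ccccc1
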